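**Plan**
- Retrosynthesis: (a) the MOM ether on the C8 oxygen of the ring B chromene is removed last; (b) both 2,2-dimethyl-2H-pyran rings are cut together, each at C3–C4 and at O1–C2, giving a biaryl bis(salicylaldehyde) and two isobutenyl units; (c) the biaryl bond is cut (Suzuki–Miyaura); (d) the prenyl group is traced back to an allyl group placed by a Claisen rearrangement.
- Enabling feature: in each chromene the atoms O1–C8a–C4a–C4=C3–C2(Me)2 are the closed valence isomer of an ortho-quinone methide 1-oxatriene (O1=C8a–C4a=C4–C3=C2Me2). C4 sits on the ring carbon next to the phenolic oxygen, so it can start as a salicylaldehyde carbon that receives an alkenyl group from boron held on O1.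
- Forward order: ring A fragment (O-allylation, Claisen, cross-metathesis to prenyl, borylation); ring B fragment (3-O-MOM protection, bromination); Suzuki coupling joins the two benzene rings; one amine-catalysed condensation with 2-methylprop-1-enylboronic acid closes both pyran rings through the biomimetic oxa-6π ring closure; MOM removal ends the route.
- Stereochemistry: the target has no stereocenter and no olefin with E/Z isomers (ring olefins are cis by constraint, the prenyl olefin carries two equal methyl groups), so nothing has to be controlled; the stereocenters of intermediate 17 are transient.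

Key step: step 8

**Route**

Step 1
Reactants: 1 5-bromo-2-hydroxybenzaldehyde; 2 allyl bromide
Product: 3 2-(allyloxy)-5-bromobenzaldehyde
Conditions: allyl bromide, K2CO3, DMF, rt
Reagents that add atoms: allyl bromide, C=CCBr
Why: Williamson ether synthesis, in which the acidic salicylaldehyde OH is deprotonated by carbonate and the phenoxide displaces bromide from the allylic halide.

Step 2
Reactants: 3 2-(allyloxy)-5-bromobenzaldehyde
Product: 4 3-allyl-5-bromo-2-hydroxybenzaldehyde
Conditions: neat under Ar, 200 °C
Reagents that add atoms: none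
Why: Aromatic Claisen rearrangement, a [3,3]-sigmatropic shift that can deliver the allyl group only to the one free ortho position (the other ortho carbon bears CHO, the para carbon bears Br) before tautomerization restores the phenol.

Step 3
Reactants: 4 3-allyl-5-bromo-2-hydroxybenzaldehyde; 5 2-methylbut-2-ene
Product: 6 5-bromo-2-hydroxy-3-(3-methylbut-2-en-1-yl)benzaldehyde
Conditions: second-generation Grubbs catalyst (3 mol%), 2-methylbut-2-ene (excess), CH2Cl2, 40 °C, sealed tube
Reagents that add atoms: 2-methylbut-2-ene, CC=C(C)C
Why: Olefin cross-metathesis, in which the terminal allyl olefin exchanges its CH2 end for the isopropylidene end of the excess trisubstituted olefin, and the trisubstituted prenyl product should not re-enter the cycle.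

Step 4
Reactants: 6 5-bromo-2-hydroxy-3-(3-methylbut-2-en-1-yl)benzaldehyde; 7 bis(pinacolato)diboron
Product: 8 2-hydroxy-3-(3-methylbut-2-en-1-yl)-5-(4,4,5,5-tetramethyl-1,3,2-dioxaborolan-2-yl)benzaldehyde
Conditions: B2pin2, Pd(dppf)Cl2 (3 mol%), KOAc, 1,4-dioxane, 85 °C
Reagents that add atoms: bis(pinacolato)diboron, CC1(C)OB(OC1(C)C)B1OC(C)(C)C(C)(C)O1
Why: Miyaura borylation, in which the weak acetate base promotes transmetalation with the diboron reagent but not a following Suzuki homocoupling, and the phenol, aldehyde and prenyl olefin are left untouched.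

Step 5
Reactants: 9 2,3-dihydroxybenzaldehyde; 10 chloromethyl methyl ether
Product: 11 2-hydroxy-3-(methoxymethoxy)benzaldehyde
Conditions: NaH (2.2 equiv), DMSO, rt; then MOMCl (1.0 equiv); mild acidic work-up
Reagents that add atoms: chloromethyl methyl ether, COCCl
Why: O-alkylation of the dianion (Williamson type), in which the 3-phenoxide, neither chelated nor conjugated to the formyl group, is the more nucleophilic oxygen and should take the single equivalent of MOMCl.

Step 6
Reactants: 11 2-hydroxy-3-(methoxymethoxy)benzaldehyde; 12 N-bromosuccinimide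
Product: 13 5-bromo-2-hydroxy-3-(methoxymethoxy)benzaldehyde
Conditions: NBS (1.0 equiv), MeCN, 0 °C to rt
Reagents that add atoms: N-bromosuccinimide, O=C1CCC(=O)N1Br
Why: Electrophilic aromatic bromination directed para to the free OH (also meta to CHO), with NBS chosen because it forms no HBr that could cleave the MOM acetal.

Step 7
Reactants: 8 2-hydroxy-3-(3-methylbut-2-en-1-yl)-5-(4,4,5,5-tetramethyl-1,3,2-dioxaborolan-2-yl)benzaldehyde; 13 5-bromo-2-hydroxy-3-(methoxymethoxy)benzaldehyde
Product: 14 4,4'-dihydroxy-5-(methoxymethoxy)-5'-(3-methylbut-2-en-1-yl)-[1,1'-biphenyl]-3,3'-dicarbaldehyde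
Conditions: Pd(dppf)Cl2 (3 mol%), K2CO3 (4 equiv), 1,4-dioxane/H2O 4:1, 80 °C; work-up at pH 5
Reagents that add atoms: none
Why: Suzuki–Miyaura coupling, which tolerates both partners as unprotected phenoxides under aqueous carbonate and leaves the aldehydes, the MOM ether and the prenyl olefin unchanged.

Step 8
Reactants: 14 4,4'-dihydroxy-5-(methoxymethoxy)-5'-(3-methylbut-2-en-1-yl)-[1,1'-biphenyl]-3,3'-dicarbaldehyde; 15 2-methylprop-1-enylboronic acid; 16 dibenzylamine (catalytic, regenerated)
Product: 19 6-[8-(methoxymethoxy)-2,2-dimethyl-2H-chromen-6-yl]-2,2-dimethyl-8-(3-methylbut-2-en-1-yl)-2H-chromene, via bis(allylic amine) Petasis adduct 17 (not isolated), via ring B ortho-quinone methide 18 (not isolated)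
Conditions: 15 (3 equiv), Bn2NH (40 mol%), 1,4-dioxane, 90 °C, Ar
Reagents that add atoms: 2-methylprop-1-enylboronic acid, CC(C)=CB(O)O
Why: Each salicylaldehyde unit condenses with Bn2NH to an iminium ion whose neighbouring phenoxide binds the alkenylboronic acid as a tetracoordinate boronate, and this boronate hands its 2-methylprop-1-enyl group intramolecularly to the iminium carbon (Petasis borono-Mannich step, new C4–C3 bond, adduct 17, drawn with both aldehydes converted). At 90 °C the ortho-hydroxybenzylic amine should lose Bn2NH to give the ortho-quinone methide 1-oxatriene (18, drawn for ring B with ring A already closed; ring A passes through the analogous species), which closes between the phenolic oxygen and the CMe2 terminus (new O1–C2 bond) and regains aromaticity, so the amine turns over. The closest known reaction type is the amine-catalysed condensation of salicylaldehydes with alkenylboronic acids to 2H-chromenes, run here on both aldehydes of 14 in one flask. Both pyran rings close in the same mode, a thermal disrotatory oxa-6π electrocyclization that copies the presumed biosynthetic ring closure, with the exocyclic double bond of the quinone methide free to equilibrate to the geometry that can close. No stereocenter remains in 19, because the two aminated benzylic carbons of 17 become sp2 again and the new ring olefins are cis by ring constraint. The step needs site selectivity for the aldehyde carbon and the oxygen next to it, which is secured because only an aldehyde with a free ortho OH can bind boron and form the quinone methide, the second oxygen of ring B is blocked as its MOM ether, and the isolated prenyl olefin takes no part.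

Step 9
Reactants: 19 6-[8-(methoxymethoxy)-2,2-dimethyl-2H-chromen-6-yl]-2,2-dimethyl-8-(3-methylbut-2-en-1-yl)-2H-chromene
Product: 20 6-[2,2-dimethyl-8-(3-methylbut-2-en-1-yl)-2H-chromen-6-yl]-2,2-dimethyl-2H-chromen-8-ol
Conditions: HCl (cat.), MeOH, 40 °C
Reagents that add atoms: none
Why: Acid-catalysed methanolysis of the aryl MOM acetal, which should spare the prenyl group because its neighbouring oxygen is already locked in the ring A pyran (no acid-induced chroman formation) and should leave the chromene olefins intact under these mild conditions.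

**Compound list**
1 | 5-bromo-2-hydroxybenzaldehyde | O=Cc1cc(Br)ccc1O | starting material
2 | allyl bromide | C=CCBr | starting material
3 | 2-(allyloxy)-5-bromobenzaldehyde | C=CCOc1ccc(Br)cc1C=O | intermediate
4 | 3-allyl-5-bromo-2-hydroxybenzaldehyde | C=CCc1cc(Br)cc(C=O)c1O | intermediate
5 | 2-methylbut-2-ene | CC=C(C)C | starting material
6 | 5-bromo-2-hydroxy-3-(3-methylbut-2-en-1-yl)benzaldehyde | CC(C)=CCc1cc(Br)cc(C=O)c1O | intermediate
7 | bis(pinacolato)diboron | CC1(C)OB(OC1(C)C)B1OC(C)(C)C(C)(C)O1 | starting material
8 | 2-hydroxy-3-(3-methylbut-2-en-1-yl)-5-(4,4,5,5-tetramethyl-1,3,2-dioxaborolan-2-yl)benzaldehyde | CC(C)=CCc1cc(B2OC(C)(C)C(C)(C)O2)cc(C=O)c1O | intermediate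
9 | 2,3-dihydroxybenzaldehyde | O=Cc1cccc(O)c1O | starting material
10 | chloromethyl methyl ether | COCCl | starting material
11 | 2-hydroxy-3-(methoxymethoxy)benzaldehyde | COCOc1cccc(C=O)c1O | intermediate
12 | N-bromosuccinimide | O=C1CCC(=O)N1Br | starting material
13 | 5-bromo-2-hydroxy-3-(methoxymethoxy)benzaldehyde | COCOc1cc(Br)cc(C=O)c1O | intermediate
14 | 4,4'-dihydroxy-5-(methoxymethoxy)-5'-(3-methylbut-2-en-1-yl)-[1,1'-biphenyl]-3,3'-dicarbaldehyde | CC(C)=CCc1cc(-c2cc(OCOC)c(O)c(C=O)c2)cc(C=O)c1O | intermediate
15 | 2-methylprop-1-enylboronic acid | CC(C)=CB(O)O | starting material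
16 | dibenzylamine | C(NCc1ccccc1)c1ccccc1 | starting material
17 | 3,3'-bis[1-(dibenzylamino)-3-methylbut-2-en-1-yl]-5-(methoxymethoxy)-5'-(3-methylbut-2-en-1-yl)-[1,1'-biphenyl]-4,4'-diol (mixture of diastereomers) | CC(C)=CCc1cc(-c2cc(OCOC)c(O)c(C(C=C(C)C)N(Cc3ccccc3)Cc3ccccc3)c2)cc(C(C=C(C)C)N(Cc2ccccc2)Cc2ccccc2)c1O | intermediate
18 | 4-[2,2-dimethyl-8-(3-methylbut-2-en-1-yl)-2H-chromen-6-yl]-2-(methoxymethoxy)-6-(3-methylbut-2-en-1-ylidene)cyclohexa-2,4-dien-1-one (ring B ortho-quinone methide, exocyclic olefin geometry not fixed) | CC(C)=CCc1cc(C2=CC(=CC=C(C)C)C(=O)C(OCOC)=C2)cc2c1OC(C)(C)C=C2 | intermediate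
19 | 6-[8-(methoxymethoxy)-2,2-dimethyl-2H-chromen-6-yl]-2,2-dimethyl-8-(3-methylbut-2-en-1-yl)-2H-chromene | CC(C)=CCc1cc(-c2cc(OCOC)c3c(c2)C=CC(C)(C)O3)cc2c1OC(C)(C)C=C2 | intermediate
20 | 6-[2,2-dimethyl-8-(3-methylbut-2-en-1-yl)-2H-chromen-6-yl]-2,2-dimethyl-2H-chromen-8-ol | CC(C)=CCc1cc(-c2cc(O)c3c(c2)C=CC(C)(C)O3)cc2c1OC(C)(C)C=C2 | target

**Count**
Total steps: 9. Longest linear sequence: 7 steps (steps 1, 2, 3, 4, 7, 8, 9).

**Steps most likely to fail**

Step 8. The alkenyl transfer from boron may be slow on the second aldehyde, the alkenylboronic acid may protodeboronate at 90 °C, or the sequence may stall at the aminophenol stage, leaving only one pyran ring closed. The fallback sets out from 14 and comes back at 19. Compound 14 is treated with 2-methylprop-1-enylmagnesium bromide (about 5 equiv, two of them spent on the phenols) in THF at 0 °C to give, after NH4Cl quench, 3,3'-bis(1-hydroxy-3-methylbut-2-en-1-yl)-5-(methoxymethoxy)-5'-(3-methylbut-2-en-1-yl)-[1,1'-biphenyl]-4,4'-diol F1. Heating F1 in toluene at 110 °C should dehydrate each ortho-hydroxybenzylic allylic alcohol to the same ortho-quinone methide, which electrocyclizes to 19.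

Step 7. The para-phenoxide boronate 8 may protodeboronate under aqueous base, or the two chelating salicylaldehyde phenoxides may slow the palladium catalyst. The fallback sets out from 6 and 13 and comes back at 19; it moves the ring closure ahead of the coupling so that no free phenol or aldehyde enters the coupling. The condensation of step 8 (15, Bn2NH cat., dioxane, 90 °C) is run on each monomer: 6 should give 6-bromo-2,2-dimethyl-8-(3-methylbut-2-en-1-yl)-2H-chromene F2, and 13 should give 6-bromo-8-(methoxymethoxy)-2,2-dimethyl-2H-chromene F3. Miyaura borylation of F2 (B2pin2, Pd(dppf)Cl2, KOAc, dioxane, 85 °C) gives 2-[2,2-dimethyl-8-(3-methylbut-2-en-1-yl)-2H-chromen-6-yl]-4,4,5,5-tetramethyl-1,3,2-dioxaborolane F4. Suzuki–Miyaura coupling of F4 with F3 (Pd(dppf)Cl2, K2CO3, dioxane/H2O, 80 °C) gives 19.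

Step 5. The single equivalent of MOMCl may be shared between the two oxygens, or double alkylation may occur, giving mixtures. The fallback sets out from 9 and comes back at 11. Both hydroxyls are protected (MOMCl 10 in excess, iPr2NEt, CH2Cl2, rt) to give 2,3-bis(methoxymethoxy)benzaldehyde F5. The MOM group ortho to the formyl group is then cleaved selectively with MgBr2·OEt2 in Et2O at rt, where chelation between the formyl oxygen and the neighbouring acetal oxygen activates only that group, to give 11.

**Further compounds**
F1 | step 8 | 3,3'-bis(1-hydroxy-3-methylbut-2-en-1-yl)-5-(methoxymethoxy)-5'-(3-methylbut-2-en-1-yl)-[1,1'-biphenyl]-4,4'-diol (mixture of diastereomers) | CC(C)=CCc1cc(-c2cc(OCOC)c(O)c(C(O)C=C(C)C)c2)cc(C(O)C=C(C)C)c1O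
F2 | step 7 | 6-bromo-2,2-dimethyl-8-(3-methylbut-2-en-1-yl)-2H-chromene | CC(C)=CCc1cc(Br)cc2c1OC(C)(C)C=C2
F3 | step 7 | 6-bromo-8-(methoxymethoxy)-2,2-dimethyl-2H-chromene | COCOc1cc(Br)cc2c1OC(C)(C)C=C2
F4 | step 7 | 2-[2,2-dimethyl-8-(3-methylbut-2-en-1-yl)-2H-chromen-6-yl]-4,4,5,5-tetramethyl-1,3,2-dioxaborolane | CC(C)=CCc1cc(B2OC(C)(C)C(C)(C)O2)cc2c1OC(C)(C)C=C2
F5 | step 5 | 2,3-bis(methoxymethoxy)benzaldehyde | COCOc1cccc(C=O)c1OCOC
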